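## Retrosynthetic overview

1. Ring numbering: C1 chain-bearing tertiary carbinol, C2 CH2, C3 C=O, C4=C5 alkene, C6 secondary carbinol. The plan rests on the oxygen atoms at C3 and C6 of the single six-membered carbocycle. They occupy the two allylic ends of the C4=C5 double bond, which is the pattern left when the O–O bond of a 3,6-dihydro-1,2-dioxine is broken.
2. Target ⇒ (desilylation) its C1 triethylsilyl ether ⇒ (amine-induced peroxide opening, then singlet-oxygen [4+2]) (S)-1-(heptadec-8-enyl)cyclohexa-2,4-dienyl triethylsilyl ether + O2. The C1 centre directs the new C6 centre.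
3. Diene ⇒ (formate hydrogenolysis, kinetic enol triflation, silylation) (S)-4-alkyl-4-hydroxycyclohex-2-enone ⇒ (ene-reductase desymmetrisation) achiral para-quinol.
4. para-Quinol ⇒ (hypervalent-iodine dearomatisation, desilylation) 4-alkylphenol silyl ether ⇒ (nickel decarboxylative arylation) redox-active ester of oleic acid + silyl-protected 4-iodophenol.
5. Ring order: the carbocycle comes from the arene and is never built. The only ring formed is the peroxide bridge of a transient 2,3-dioxabicyclo[2.2.2]oct-5-ene, and it is opened again in the same flask.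

Key step: step 9

Assumption: step 5 uses an ene-reductase selected to give the S enone; the sense is to be verified on the first batch.

## Route

Step 1
Reactants: 1 oleic acid
Product: 2 1,3-dioxoisoindolin-2-yl (Z)-octadec-9-enoate
Conditions: N-hydroxyphthalimide, DIC, DMAP (cat.), CH2Cl2, rt
Reagents that add atoms: N-hydroxyphthalimide, O=C1c2ccccc2C(=O)N1O
Why: Carbodiimide (Steglich-type) esterification activates the carboxyl group as the O-acylisourea, which N-hydroxyphthalimide intercepts to give the redox-active ester without touching the Z alkene.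

Step 2
Reactants: 2 1,3-dioxoisoindolin-2-yl (Z)-octadec-9-enoate; 3 tert-butyl(4-iodophenoxy)dimethylsilane
Product: 4 tert-butyl{4-[(Z)-heptadec-8-en-1-yl]phenoxy}dimethylsilane
Conditions: NiBr2·glyme (cat.), 4,4'-di-tert-butyl-2,2'-bipyridine (cat.), Zn dust, DMA, rt
Reagents that add atoms: none
Why: In this nickel-catalysed decarboxylative cross-electrophile coupling, zinc-driven single-electron reduction of the phthalimide ester releases CO2 and the primary heptadec-8-enyl radical, which the aryl–nickel species from the aryl iodide captures and reductively eliminates to the alkylarene, the alkene being too remote for radical cyclisation and so keeping its Z geometry.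

Step 3
Reactants: 4 tert-butyl{4-[(Z)-heptadec-8-en-1-yl]phenoxy}dimethylsilane
Product: 5 4-[(Z)-heptadec-8-en-1-yl]phenol
Conditions: TBAF, THF, 0 °C; H2O
Reagents that add atoms: none
Why: Fluoride attacks silicon and releases the phenoxide (standard aryl silyl ether cleavage), and nothing else in the molecule is sensitive to fluoride or mild base.

Step 4
Reactants: 5 4-[(Z)-heptadec-8-en-1-yl]phenol
Product: 6 4-[(Z)-heptadec-8-en-1-yl]-4-hydroxycyclohexa-2,5-dien-1-one (achiral para-quinol)
Conditions: PhI(OAc)2, MeCN/H2O, 0 °C
Reagents that add atoms: water, O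
Why: In this hypervalent-iodine oxidative dearomatisation, ligand exchange of the phenol on PhI(OAc)2 and loss of iodobenzene make the alkyl-bearing para carbon electrophilic, water adds there to give the achiral para-quinol, and the unactivated chain alkene does not react with this oxidant without a strong acid.

Step 5
Reactants: 6 4-[(Z)-heptadec-8-en-1-yl]-4-hydroxycyclohexa-2,5-dien-1-one
Product: 7 (S)-4-[(Z)-heptadec-8-en-1-yl]-4-hydroxycyclohex-2-en-1-one
Conditions: ene-reductase (panel hit giving the S enone), NADP+ (cat.), glucose dehydrogenase, D-glucose, KH2PO4/K2HPO4 buffer pH 7, DMSO (10% v/v), 30 °C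
Reagents that add atoms: none
Why: Flavin-dependent ene-reductases are known to desymmetrise prochiral 4,4-disubstituted cyclohexa-2,5-dienones by trans addition of hydride (flavin N5 to the β-carbon) and a proton (tyrosine to the α-carbon) to one enantiotopic alkene, and because carbonyl anchor and hydride donor are fixed in the active site, choosing the alkene amounts to choosing which C4 substituent lies against the flavin, so the small hydroxyl rather than the C17 chain should face it, which in the selected enzyme sets the S carbinol centre and leaves the second ring alkene, the chain alkene and the ketone unreduced.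

Step 6
Reactants: 7 (S)-4-[(Z)-heptadec-8-en-1-yl]-4-hydroxycyclohex-2-en-1-one
Product: 8 (S)-4-[(Z)-heptadec-8-en-1-yl]-4-(triethylsilyloxy)cyclohex-2-en-1-one
Conditions: TESOTf, 2,6-lutidine, CH2Cl2, −78 to 0 °C
Reagents that add atoms: triethylsilyl trifluoromethanesulfonate, CC[Si](CC)(CC)OS(=O)(=O)C(F)(F)F
Why: A silyl triflate with a hindered pyridine base silylates even a tertiary alcohol at low temperature (standard O-silylation), and the carbinol configuration is untouched because only the O–H bond is broken.

Step 7
Reactants: 8 (S)-4-[(Z)-heptadec-8-en-1-yl]-4-(triethylsilyloxy)cyclohex-2-en-1-one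
Product: 10 (S)-4-[(Z)-heptadec-8-en-1-yl]-4-(triethylsilyloxy)cyclohexa-1,5-dien-1-yl trifluoromethanesulfonate, via lithium dienolate 9 (not isolated)
Conditions: LiN(SiMe3)2, THF, −78 °C; N-(5-chloropyridin-2-yl)bis(trifluoromethanesulfonimide), −78 °C; H2O
Reagents that add atoms: N-(5-chloropyridin-2-yl)bis(trifluoromethanesulfonimide), O=S(=O)(N(c1ccc(Cl)cn1)S(=O)(=O)C(F)(F)F)C(F)(F)F
Why: Kinetic deprotonation can occur only at the α′ methylene (ring C3) because the γ position is the fully substituted C1, and O-sulfonylation of the resulting cross-conjugated lithium dienolate at −78 °C gives the 2-triflyloxy-1,3-diene (enol triflate synthesis) before any loss of silanolate can set in.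

Step 8
Reactants: 10 (S)-4-[(Z)-heptadec-8-en-1-yl]-4-(triethylsilyloxy)cyclohexa-1,5-dien-1-yl trifluoromethanesulfonate
Product: 11 (S)-triethyl({1-[(Z)-heptadec-8-en-1-yl]cyclohexa-2,4-dien-1-yl}oxy)silane
Conditions: Pd(OAc)2 (5 mol %), PPh3 (10 mol %), HCO2H (2 equiv), Et3N (3 equiv), DMF, rt to 40 °C
Reagents that add atoms: none
Why: In this palladium-catalysed formate hydrogenolysis of an enol triflate, oxidative addition of the C–OTf bond to zerovalent palladium, exchange of triflate for formate, loss of CO2 and C–H reductive elimination replace OTf by H with the diene in place, while the excess of amine over acid keeps the medium basic so that the tertiary allylic silyl ether neither ionises nor eliminates to the arene.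

Step 9
Reactants: 11 (S)-triethyl({1-[(Z)-heptadec-8-en-1-yl]cyclohexa-2,4-dien-1-yl}oxy)silane; 12 dioxygen
Product: 14 (4S,5S)-5-[(Z)-heptadec-8-en-1-yl]-4-hydroxy-5-(triethylsilyloxy)cyclohex-2-en-1-one, via bicyclic endoperoxide 13 (not isolated)
Conditions: O2 (1 atm), tetraphenylporphyrin (cat.), CH2Cl2, white LED, −78 °C; lamp off, Ar purge; Et3N, −78 to 0 °C
Reagents that add atoms: dioxygen (12), O=O
Why: The porphyrin sensitiser excites triplet dioxygen to singlet oxygen, which adds in a concerted suprafacial [4+2] manner to the termini C3 and C6 of the ring-locked s-cis diene of 11 to give 13; once the lamp is off, Et3N removes the bridgehead hydrogen at C3, the O–O bond breaks in the same event to the C3 ketone and the C6 alkoxide, and the ammonium ion returns the proton to give 14. The closest known reaction type is photooxygenation of cyclohexa-1,3-dienes to 2,3-dioxabicyclo[2.2.2]oct-5-enes followed by Kornblum–DeLaMare rearrangement to 4-hydroxycyclohex-2-enones. The only ring closed is the six-membered 1,2-dioxine ring of the bicycle, formed by cycloaddition with both C–O bonds made at once, and it is opened again in the same flask, so no ring is added to the final skeleton. The new C6 centre (and the short-lived C3 centre) is controlled by the existing C1 centre through the choice of diene face: the allylic C1–O bond with its lone pairs and the triethylsilyl group disfavour approach of the electron-rich dienophile on their side, whereas the small O2 molecule is little hindered by the chain methylene, whose remainder can turn away from the ring, so the bridge should form anti to the siloxy group and the C6–O bond, which is not broken afterwards, should end up trans to the C1–O bond (4S,5S). Chemoselectivity over the chain alkene is secured because an isolated 1,2-dialkyl cis alkene can only undergo a slow ene reaction while the cyclic diene is a fast acceptor and irradiation is stopped at full conversion of 11; regioselectivity of the proton abstraction is secured because C3–H is flanked by the C2 methylene while C6–H lies next to the fully substituted C1. The amine is added only in the dark, since amines quench singlet oxygen, and the exposure is kept cold and brief, since 14 is a β-siloxy ketone that prolonged base could eliminate and aromatise.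

Step 10
Reactants: 14 (4S,5S)-5-[(Z)-heptadec-8-en-1-yl]-4-hydroxy-5-(triethylsilyloxy)cyclohex-2-en-1-one
Product: 15 (4S,5S)-5-[(Z)-heptadec-8-en-1-yl]-4,5-dihydroxycyclohex-2-en-1-one (target)
Conditions: HF·pyridine, pyridine, THF, 0 °C
Reagents that add atoms: none
Why: Fluoride-induced Si–O cleavage under pyridine-buffered, non-basic conditions frees the tertiary alcohol without triggering retro-aldol cleavage or β-elimination and aromatisation of the β-hydroxy ketone, and neither stereocentre is involved.

## Compound list

1 | oleic acid | CCCCCCCC/C=C\CCCCCCCC(=O)O | starting material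
2 | 1,3-dioxoisoindolin-2-yl (Z)-octadec-9-enoate | CCCCCCCC/C=C\CCCCCCCC(=O)ON1C(=O)c2ccccc2C1=O | intermediate
3 | tert-butyl(4-iodophenoxy)dimethylsilane | CC(C)(C)[Si](C)(C)Oc1ccc(I)cc1 | starting material
4 | tert-butyl{4-[(Z)-heptadec-8-en-1-yl]phenoxy}dimethylsilane | CCCCCCCC/C=C\CCCCCCCc1ccc(O[Si](C)(C)C(C)(C)C)cc1 | intermediate
5 | 4-[(Z)-heptadec-8-en-1-yl]phenol | CCCCCCCC/C=C\CCCCCCCc1ccc(O)cc1 | intermediate
6 | 4-[(Z)-heptadec-8-en-1-yl]-4-hydroxycyclohexa-2,5-dien-1-one | CCCCCCCC/C=C\CCCCCCCC1(O)C=CC(=O)C=C1 | intermediate
7 | (S)-4-[(Z)-heptadec-8-en-1-yl]-4-hydroxycyclohex-2-en-1-one | CCCCCCCC/C=C\CCCCCCC[C@]1(O)CCC(=O)C=C1 | intermediate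
8 | (S)-4-[(Z)-heptadec-8-en-1-yl]-4-(triethylsilyloxy)cyclohex-2-en-1-one | CCCCCCCC/C=C\CCCCCCC[C@]1(O[Si](CC)(CC)CC)CCC(=O)C=C1 | intermediate
9 | lithium (S)-4-[(Z)-heptadec-8-en-1-yl]-4-(triethylsilyloxy)cyclohexa-1,5-dien-1-olate | CCCCCCCC/C=C\CCCCCCC[C@]1(O[Si](CC)(CC)CC)CC=C([O-])C=C1.[Li+] | intermediate (not isolated)
10 | (S)-4-[(Z)-heptadec-8-en-1-yl]-4-(triethylsilyloxy)cyclohexa-1,5-dien-1-yl trifluoromethanesulfonate | CCCCCCCC/C=C\CCCCCCC[C@]1(O[Si](CC)(CC)CC)CC=C(OS(=O)(=O)C(F)(F)F)C=C1 | intermediate
11 | (S)-triethyl({1-[(Z)-heptadec-8-en-1-yl]cyclohexa-2,4-dien-1-yl}oxy)silane | CCCCCCCC/C=C\CCCCCCC[C@]1(O[Si](CC)(CC)CC)CC=CC=C1 | intermediate (key-step precursor)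
12 | dioxygen | O=O | starting material
13 | (1S,4S,7S)-7-[(Z)-heptadec-8-en-1-yl]-7-(triethylsilyloxy)-2,3-dioxabicyclo[2.2.2]oct-5-ene (peroxide bridge anti to the siloxy group) | CCCCCCCC/C=C\CCCCCCC[C@]1(O[Si](CC)(CC)CC)C[C@H]2C=C[C@@H]1OO2 | intermediate (not isolated)
14 | (4S,5S)-5-[(Z)-heptadec-8-en-1-yl]-4-hydroxy-5-(triethylsilyloxy)cyclohex-2-en-1-one | CCCCCCCC/C=C\CCCCCCC[C@]1(O[Si](CC)(CC)CC)CC(=O)C=C[C@@H]1O | intermediate (key-step product)
15 | (4S,5S)-5-[(Z)-heptadec-8-en-1-yl]-4,5-dihydroxycyclohex-2-en-1-one (trans-diol) | CCCCCCCC/C=C\CCCCCCC[C@]1(O)CC(=O)C=C[C@@H]1O | target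

## Step count and risks

Total step count: 10. Longest linear sequence: 10 steps (1 to 15).

**Step 9 (highest risk).**
- The facial bias of the cycloaddition may be too small, because the face that must be attacked also carries the chain.
- The proton may be removed at the wrong bridgehead.
- The base may cause loss of silanol followed by aromatisation.
- Over-irradiation may bring ene oxidation of the chain alkene.
- A silyl shift from the C1 oxygen to the C6 oxygen would do no harm, since step 10 clears either oxygen.

The fallback replaces the base-induced fragmentation by reduction and selective oxidation. It sets out from 11, which is photooxygenated as before but without amine. The cold solution of 13 is treated with thiourea in MeOH/CH2Cl2, which reduces the O–O bond with retention at both carbons to (1S,4S,5S)-5-[(Z)-heptadec-8-en-1-yl]-5-(triethylsilyloxy)cyclohex-2-ene-1,4-diol F1. Facial isomers can be separated at this stable stage. MnO2 in CH2Cl2 should then oxidise the allylic alcohol at ring C3, which is flanked by a methylene, in preference to the neopentyl-like C6 alcohol. This route comes back at 14 without any exposure to base.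

**Step 5.**
- The very lipophilic substrate may be poorly taken up by the enzyme.
- Turnover in the aqueous medium may be slow.
- The panel may contain no enzyme that gives the S enone selectively.

The fallback replaces biocatalysis by enantiotopic deprotonation with a chiral base.
- It sets out from 6, which is silylated (TESOTf, 2,6-lutidine) to 4-[(Z)-heptadec-8-en-1-yl]-4-(triethylsilyloxy)cyclohexa-2,5-dien-1-one F2.
- Both enone double bonds are reduced by conjugate hydride delivery with [(Ph3P)CuH]6 in wet toluene, which leaves the isolated alkene alone. This gives 4-[(Z)-heptadec-8-en-1-yl]-4-(triethylsilyloxy)cyclohexan-1-one F3.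
- F3 is treated with lithium bis(1-phenylethyl)amide (the R,R or S,S enantiomer, whichever leads to the S series), LiCl and TMSCl present from the start, in THF at −100 °C. This gives (S)-triethyl({1-[(Z)-heptadec-8-en-1-yl]-4-(trimethylsilyloxy)cyclohex-3-en-1-yl}oxy)silane F4.
- Saegusa–Ito dehydrosilylation with Pd(OAc)2 in MeCN comes back to the route at 8.

**Step 8.**
- The product may lose silanol and aromatise under warm palladium/formate conditions.
- The diene may be over-reduced.
- Palladium hydride may isomerise the Z alkene.

The fallback replaces triflation and hydrogenolysis by a Shapiro reaction, which avoids palladium and acid altogether. It sets out from 8, which is condensed with 2,4,6-triisopropylbenzenesulfonyl hydrazide in THF at rt to the (S)-enone 2,4,6-triisopropylbenzenesulfonylhydrazone F5 (C=N geometry not defined). Treatment with n-BuLi (2.2 equiv) in THF/TMEDA from −78 to 0 °C removes N–H and the α′ proton. Sulfinate and nitrogen are then expelled, and the dienyllithium is quenched with water. This comes back to the route at 11 and bypasses 9 and 10.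

## Further compounds

F1 | step 9 | (1S,4S,5S)-5-[(Z)-heptadec-8-en-1-yl]-5-(triethylsilyloxy)cyclohex-2-ene-1,4-diol | CCCCCCCC/C=C\CCCCCCC[C@]1(O[Si](CC)(CC)CC)C[C@H](O)C=C[C@@H]1O
F2 | step 5 | 4-[(Z)-heptadec-8-en-1-yl]-4-(triethylsilyloxy)cyclohexa-2,5-dien-1-one | CCCCCCCC/C=C\CCCCCCCC1(O[Si](CC)(CC)CC)C=CC(=O)C=C1
F3 | step 5 | 4-[(Z)-heptadec-8-en-1-yl]-4-(triethylsilyloxy)cyclohexan-1-one | CCCCCCCC/C=C\CCCCCCCC1(O[Si](CC)(CC)CC)CCC(=O)CC1
F4 | step 5 | (S)-triethyl({1-[(Z)-heptadec-8-en-1-yl]-4-(trimethylsilyloxy)cyclohex-3-en-1-yl}oxy)silane | CCCCCCCC/C=C\CCCCCCC[C@]1(O[Si](CC)(CC)CC)CCC(O[Si](C)(C)C)=CC1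
F5 | step 8 | N'-{(S)-4-[(Z)-heptadec-8-en-1-yl]-4-(triethylsilyloxy)cyclohex-2-en-1-ylidene}-2,4,6-triisopropylbenzenesulfonohydrazide | CCCCCCCC/C=C\CCCCCCC[C@]1(O[Si](CC)(CC)CC)CCC(=NNS(=O)(=O)c2c(C(C)C)cc(C(C)C)cc2C(C)C)C=C1
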